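No rate constant was on the table, so the meeting worked from the readings of the earlier runs.

all flasks: electrophile 0.50 M
- dawn: nucleophile 0.55 M; run made earlier
- noon: nucleophile 0.99 M; run made earlier
- autumn: nucleophile 2.1 M; run made earlier
- teal: nucleophile 0.500 M; time 5.0 d
- amber: nucleophile 1.00 M; time 5.0 d
- blue: nucleophile 2.00 M; time 5.0 d

| run | time / d | electrophile / % | target / % |
|---|---|---|---|
| dawn | 1.25 | 74 | 23 |
| dawn | 2.50 | 72 | 27 |
| dawn | 4.00 | 72 | 25 |
| dawn | 5.00 | 72 | 27 |
| noon | 1.25 | 68 | 29 |
| noon | 2.50 | 69 | 31 |
| noon | 4.00 | 65 | 37 |
| noon | 5.00 | 63 | 34 |
| autumn | 1.25 | 59 | 41 |
| autumn | 2.50 | 58 | 43 |
| autumn | 4.00 | 56 | 42 |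
| autumn | 5.00 | 54 | 43 |

(standard deviation of a reading: 1.5 percentage points)

- the numbers in the tables scatter by 1.5 percentage points (one standard deviation)

- part of the electrophile that has reacted at the end, teal
- part of the electrophile that has reacted at the end, amber
- part of the electrophile that has reacted at the end, blue
- what raising the concentration of nucleophile from its lowest to its highest value here does to the part of the electrophile that has reacted (changes below 5 percentage points count as none) (no change / it rises / it falls)

The chair opened by noting that the new flasks are asked at 5.0 d, the time of the last reading in each earlier run, so the members agreed to work from those last readings. One member added that in dawn the electrophile and target, at 72% and 27%, made up about the whole charge, so the target could stand for the part reacted.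

A second member then argued that the nucleophile charge should be counted in doublings. From dawn to autumn it rose by 1.93 doublings and the target by 16 percentage points, so each doubling won 8.3 points. She named this the doubling gain: the points of target won per doubling of the nucleophile charge, with electrophile and time held. As a test, she reckoned noon from dawn, which gave 34.0% against a reading of 34%.

Her own reckoning from dawn gave 25.9% for teal, 34.1% for amber and 42.4% for blue. The two doublings from teal to blue add 17 points, more than the 5 points that counts as a change.

The forecaster reported 26.5%, 36% and 44%, with the verdict it rises, saying: “The new runs almost repeat the earlier ones, so I interpolate”. For blue, the forecast stood above her reckoning, and the meeting left that difference open.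

The flasks gave 26.2% for teal, 34.2% for amber and 41.9% for blue: it rises, by 16 points.

    nucleophile + acid set free ⇌ protonated nucleophile, settled at all times (K = 370 /M)
    2 nucleophile → self-condensation product (k = 0.350 /M/h)
    electrophile + nucleophile ⇌ acid set free + target (K = 5.80, k = 0.120 /M/h)

The two doublings from teal to blue were reckoned at 17 points, and the flasks differ by 16 points. A neighbour flask, amber with 1.7 M of nucleophile, is reckoned from amber and the doubling gain at 40.5%, and it gives 40.1%. Blue falls short of full reaction mainly because the nucleophile is lost to self-condensation product: the blue run with that reaction taken away reaches >99.9% instead of 41.9%. In blue as it stands, the nucleophile runs out first, its free part at the end down to 0.393% of its charge.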